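## Retrosynthetic overview
1. Both indole rings are bought intact, one already carrying the 6-Br. The central imidazole is the only ring formed, and it is formed last.
2. The imidazole is cut at N1–C5 and N3–C4. N–C2–N comes from 6-bromoindole-3-carboxamidine and C4–C5 from 3-(chloroacetyl)indole, which places the bromoindole on C2 and the plain indole on C4(5).
3. The amidine comes from 6-bromo-1H-indole-3-carbonitrile by addition of an aluminium amide to C≡N.
4. The α-chloroketone comes from indole and chloroacetyl chloride by C3 acylation.
5. The route is convergent, uses no protecting groups and sets no stereocentres.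

Assumption: the target SMILES holds no stereocentre (flat, achiral heteroaromatic; the imidazole N–H tautomers are one compound), so "single enantiomer" needs no action.

## Route

Step 1
Reactants: 1 6-bromo-1H-indole-3-carbonitrile
Product: 3 6-bromo-1H-indole-3-carboximidamide hydrochloride, via aluminium amidinate adduct 2 (not isolated)
Conditions: AlMe3 (5 equiv), NH4Cl (5 equiv), PhMe, 0 °C to rt until CH4 stops; then 1, 90 °C, 18 h; poured onto moist SiO2/CHCl3 slurry, eluted with MeOH, triturated with Et2O
Reagents that add atoms: ammonium chloride [NH4+].[Cl-] (N and Cl of 3); trimethylaluminium C[Al](C)C (atoms only in 2, lost on work-up)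
Why: In this Garigipati amidine synthesis the amino(chloro)methylaluminium is Lewis acidic enough to activate even this deactivated (vinylogous cyanamide) nitrile and deliver NH2 to it, while the excess reagent only aluminates the indole N–H reversibly, the aryl bromide is inert, and no stereocentre is formed.

Step 2
Reactants: 4 1H-indole; 5 chloroacetyl chloride
Product: 6 2-chloro-1-(1H-indol-3-yl)ethan-1-one
Conditions: pyridine (1.0 equiv), 1,4-dioxane, 60 °C, 1 h; H2O, filtered, recrystallised from EtOH
Reagents that add atoms: none
Why: This is a Friedel–Crafts-type electrophilic acylation at the most nucleophilic indole position (C3), in which pyridine takes up HCl so the indole does not oligomerise, the acyl chloride reacts far faster than the alkyl chloride, and no stereocentre is formed.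

Step 3
Reactants: 3 6-bromo-1H-indole-3-carboximidamide hydrochloride; 6 2-chloro-1-(1H-indol-3-yl)ethan-1-one
Product: 10 nortopsentin B [2-(6-bromo-1H-indol-3-yl)-4-(1H-indol-3-yl)-1H-imidazole], via free amidine 7 (not isolated), via N-(2-oxoethyl)amidine 8 (not isolated), via 4-hydroxyimidazoline 9 (not isolated)
Conditions: 3 (1.2 equiv), KHCO3 (4 equiv), THF/H2O 4:1, reflux, N2; 6 in THF added over 1 h, then reflux 16 h
Reagents that add atoms: none
Why: In this classical amidine/α-haloketone imidazole synthesis the liberated amidine displaces chloride (SN2), its second nitrogen adds 5-exo to the ketone and water is lost with aromatisation as the driving force, while bicarbonate is too weak to deprotonate the indole N–H groups and the transient carbinol centre of 9 is racemic and destroyed on dehydration.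

## Compound list
1 | 6-bromo-1H-indole-3-carbonitrile | N#Cc1c[nH]c2cc(Br)ccc12 | starting material
2 | 6-bromo-N'-[chloro(methyl)alumanyl]-1H-indole-3-carboximidamide (aluminium amidinate adduct, indole N–H drawn free, not isolated) | NC(=N[Al](C)Cl)c1c[nH]c2cc(Br)ccc12 | intermediate
3 | 6-bromo-1H-indole-3-carboximidamide hydrochloride | N=C(N)c1c[nH]c2cc(Br)ccc12.Cl | intermediate
4 | 1H-indole | c1ccc2[nH]ccc2c1 | starting material
5 | chloroacetyl chloride | O=C(Cl)CCl | starting material
6 | 2-chloro-1-(1H-indol-3-yl)ethan-1-one | O=C(CCl)c1c[nH]c2ccccc12 | intermediate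
7 | 6-bromo-1H-indole-3-carboximidamide (free base, not isolated) | N=C(N)c1c[nH]c2cc(Br)ccc12 | intermediate
8 | 6-bromo-N-[2-(1H-indol-3-yl)-2-oxoethyl]-1H-indole-3-carboximidamide (not isolated) | N=C(NCC(=O)c1c[nH]c2ccccc12)c1c[nH]c2cc(Br)ccc12 | intermediate
9 | 2-(6-bromo-1H-indol-3-yl)-4-(1H-indol-3-yl)-4,5-dihydro-1H-imidazol-4-ol (racemic, not isolated) | OC1(c2c[nH]c3ccccc23)CNC(=N1)c1c[nH]c2cc(Br)ccc12 | intermediate
10 | nortopsentin B, 2-(6-bromo-1H-indol-3-yl)-4-(1H-indol-3-yl)-1H-imidazole (achiral) | Brc1ccc2c(-c3nc(-c4c[nH]c5ccccc45)c[nH]3)c[nH]c2c1 | target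

## Counts
- **Total step count:** 3 (steps 1 and 2 are independent branches; step 3 joins them).
- **Longest linear sequence:** 2 (1 → 3 → 10, or 4 → 6 → 10).

## Steps most likely to fail, in order of risk, with fallbacks

(a) The amidination, step 1. The nitrile is conjugated with the indole nitrogen and becomes still less electrophilic once the N–H is metalated. Conversion may therefore stall, and the polar salt is hard to free from aluminium residues.
- The fallback sets out from 1 and comes back at 3. It uses an α-effect nucleophile and a reductive N–O cleavage instead of an amide addition.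
- Compound 1 is refluxed with NH2OH·HCl/K2CO3 in EtOH to give the amidoxime (Z)-6-bromo-N'-hydroxy-1H-indole-3-carboximidamide F1.
- Ac2O in AcOH at rt converts F1 into (Z)-N'-acetoxy-6-bromo-1H-indole-3-carboximidamide F2.
- Zn dust in AcOH at rt cleaves the N–O bond without touching the aryl bromide. Evaporation from methanolic HCl then delivers 3.

(b) The union, step 3. The intermolecular alkylation competes with hydrolysis of 6 in the aqueous base and with further N-alkylation of 10 by 6. In addition, 6 is a less reactive SN2 partner than a normal phenacyl halide.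
- The fallback sets out from 6 (and uses 3) and comes back at 8. It reverses the polarity of the C–N bond formation.
- Compound 6 with NaN3 in DMF at rt gives 2-azido-1-(1H-indol-3-yl)ethan-1-one F3.
- Hydrogenation (H2, Pd/C, MeOH, 1.1 equiv HCl) gives 2-amino-1-(1H-indol-3-yl)ethan-1-one hydrochloride F4. This fragment holds no bromine, so hydrogenation is safe.
- Compound 3 is free-based to 7 with NaOMe in MeOH, and 7 (2 equiv) is heated with F4 in n-BuOH at 115 °C under N2.
- The amino ketone nitrogen attacks the amidine carbon and ammonia is expelled (transamidination), which gives 8. At this temperature 8 closes through 9 to 10.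

(c) The acylation, step 2. N-acylation, 1,3-diacylation and acid-induced indole oligomerisation can keep the yield low.
- The fallback sets out from 4 and comes back at 8. The acyl group is installed without halogen, and the halogen is added afterwards.
- Compound 4 with Et2AlCl and then AcCl in CH2Cl2 at 0 °C gives 1-(1H-indol-3-yl)ethan-1-one F5.
- Enol-selective α-bromination with CuBr2 (2 equiv) in refluxing EtOAc/CHCl3 gives 2-bromo-1-(1H-indol-3-yl)ethan-1-one F6.
- F6 takes the place of 6 under the conditions of step 3 and alkylates 7 to the same intermediate 8.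

## Further compounds
F1 | step 1 | (Z)-6-bromo-N'-hydroxy-1H-indole-3-carboximidamide | N/C(=N\O)c1c[nH]c2cc(Br)ccc12
F2 | step 1 | (Z)-N'-acetoxy-6-bromo-1H-indole-3-carboximidamide | CC(=O)O/N=C(\N)c1c[nH]c2cc(Br)ccc12
F3 | step 3 | 2-azido-1-(1H-indol-3-yl)ethan-1-one | [N-]=[N+]=NCC(=O)c1c[nH]c2ccccc12
F4 | step 3 | 2-amino-1-(1H-indol-3-yl)ethan-1-one hydrochloride | NCC(=O)c1c[nH]c2ccccc12.Cl
F5 | step 2 | 1-(1H-indol-3-yl)ethan-1-one | CC(=O)c1c[nH]c2ccccc12
F6 | step 2 | 2-bromo-1-(1H-indol-3-yl)ethan-1-one | O=C(CBr)c1c[nH]c2ccccc12
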